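**Small charge.** A small charge of coupling partner (B) already shows where first product (M) goes. The reckoning here assumes that starting material (A) gives M with one B, and that double product (D) costs a second B.

| flask | starting material | coupling partner | remark | time |
|---|---|---|---|---|
| violet | 0.30 M | 0.18 M | run made earlier |  |
| grey | 0.30 M | 0.72 M | run made earlier |  |
| blue | 0.15 M | 0.36 M | run made earlier |  |
| flask | 0.30 M | 0.360 M |  | 2.5 h |

| run | time / min | starting material / % | first product / % |
|---|---|---|---|
| violet | 30.0 | 82.8 | 5.4 |
| violet | 60.0 | 73.2 | 2.9 |
| violet | 90.0 | 64.3 | 2.2 |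
| violet | 120 | 59.1 | 3.3 |
| grey | 15.0 | 67.3 | 11.9 |
| grey | 40.0 | 40.2 | 8.1 |
| grey | 80.0 | 21.9 | 4.7 |
| grey | 120 | 12.6 | 1.6 |
| blue | 15.0 | 81.5 | 8.9 |
| blue | 40.0 | 62.7 | 9.3 |
| blue | 80.0 | 40.0 | 6.5 |
| blue | 120 | 27.3 | 3.5 |

(standard deviation of a reading: 1 percentage point)

1. amount of starting material at 2.5 h, in percent of the starting material charged
2. amount of first product at 2.5 h, in percent of the starting material charged
3. amount of double product at 2.5 h, in percent of the starting material charged
4. amount of tris adduct at 2.5 h, in percent of the starting material charged

- a reading or a percentage of tris adduct counts all its forms, free or not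

**Main step.** The first grey reading gives A + B → M a constant k of 0.0393 L mol⁻¹ min⁻¹. With this step alone, one B spent per A, the flask keeps 28.2% of its A.

**Partner-free exit.** At the last violet reading, one B per A used and a second for each M lost would cost 0.235 M, more than the 0.18 M charged. So in the violet run part of M leaves without B.

**Partner toll.** In the grey run, the slope of ln A between the last two readings implies 0.351 M of B left. B used per A used is then one plus φ, with φ = 0.474, the selectivity of lost M towards D. If a partner-free loss competes with a step in B, φ = B̄/(B̄ + B×). Here B̄ lies midway between the B charge and that charge less the A charge. The grey run gives 0.632 M for B×, the crossover level, at which both exits of M run equally fast.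

**This flask.** B̄ = 0.210 M gives φ = 0.249. One plus φ times the A charge is 0.375 M, against the 0.360 M of B charged, so B is taken as one plus φ times A. The flask then keeps 31.1% of its A, more than the 28.2% of the main step, and φ times the A used puts D plus tris adduct (T) near 17.2%.

**The forecast.** It gives A at 32%, M at 2.5%, D at 53% and T at 12%, on the ground: “So M→D cannot consume partner.” Its D plus T of 65.0% differs from the 17.2% reckoned here.

    crystals ⇌ tris adduct, rate k1*(cs1 - [tris adduct]) while solid is left; crystals form when [tris adduct] > cs1 (solubility = 0.0710 M, k = 0.390 min⁻¹)
    starting material + first product → side product A (k = 0.0460 L mol⁻¹ min⁻¹)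
    starting material + coupling partner → first product (k = 0.0380 L mol⁻¹ min⁻¹)
    coupling partner + double product → tris adduct (k = 0.00120 L mol⁻¹ min⁻¹)
    first product → side product B (k = 0.0470 min⁻¹)
    coupling partner + first product → double product (k = 0.130 L mol⁻¹ min⁻¹)

**Result.** The flask holds A at 31.0%, M at 2.24%, D at 19.7% and T at 0.385%, so D plus T is 20.1%, while side product B holds 34.9%. The neighbouring flask charges 1.4 M of B, so B̄ = 1.25 M and φ = 0.664. With 0.383% of its A left, the same reckoning puts D plus T near 66.2%. That neighbouring flask holds 61.9% D and 9.07% T, together 71.0%.

Readings and results were computed with made-up constants; the scatter is artificial.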